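**Retrosynthetic overview** (prostanoid numbering: ester C1, ring C8–C12, ketone C9, Cl on C10, carbinol C12, omega chain C13–C20)
- Feature: in the only ring (cyclopentenone C8–C12), the C9 carbonyl, the C10=C11 alkene and the C12 tertiary alcohol form the 1,4-dioxygenated pattern of a 2,5-disubstituted furan (furan O becomes the C9 carbonyl O, furan C2–C5 become C9–C12), with C8 as the exocyclic carbinol carbon.
- Late stage: C7=C8 by selenoxide elimination and C10–Cl by epoxide opening with HCl lead back to a 4-hydroxy-4-octenyl-5-alkylcyclopentenone; chlorination is placed before dienone formation so that the nucleophilic epoxidation meets only one enone.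
- Key disconnection: C8–C12, made by oxa-Piancatelli 4π electrocyclisation of a 5-octenyl-2-furylcarbinol under a chiral phosphoric acid; this closes the one ring and sets C12.
- The furylcarbinol comes from furan, (Z)-1-bromooct-2-ene, a formyl carbon, an acetate aldol unit and a Z-selective Wittig reaction for C1–C5.

Key step: step 10

Assumption: the sense of induction of a BINOL phosphate in this closure cannot be derived with certainty from the aza series; the (R)-acid is written, and the (S)-acid would be taken instead if the first run gives the (1R,2S) enantiomer.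

**Step 1**
Reactants: 1 (Z)-oct-2-en-1-ol
Product: 2 (Z)-1-bromooct-2-ene
Conditions: CBr4, PPh3, CH2Cl2, 0 °C
Reagents that add atoms: carbon tetrabromide, BrC(Br)(Br)Br
Why: Appel reaction, in which bromide displaces the alkoxyphosphonium group of the primary allylic alcohol by direct SN2 at 0 °C and leaves the Z alkene untouched.

**Step 2**
Reactants: 3 furan; 2 (Z)-1-bromooct-2-ene
Product: 5 2-[(Z)-oct-2-enyl]furan, via 2-furyllithium 4 (not isolated)
Conditions: n-BuLi, THF, 0 °C; then 2, −78 °C to rt
Reagents that add atoms: none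
Why: α-lithiation of furan followed by SN2 alkylation of the aryllithium with the primary allylic bromide, the known route to 2-allylic furans, with the Z geometry carried over unchanged.

**Step 3**
Reactants: 5 2-[(Z)-oct-2-enyl]furan
Product: 6 5-[(Z)-oct-2-enyl]furan-2-carbaldehyde
Conditions: POCl3, DMF, 0 °C to rt; then aq. NaOAc
Reagents that add atoms: N,N-dimethylformamide, CN(C)C=O; water, O
Why: Vilsmeier–Haack formylation, in which the chloroiminium ion attacks the only free α position of the electron-rich 2-alkylfuran and is too weak an electrophile to touch the isolated Z alkene, the iminium salt being hydrolysed to the aldehyde on work-up.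

**Step 4**
Reactants: 6 5-[(Z)-oct-2-enyl]furan-2-carbaldehyde; 7 ethyl acetate
Product: 9 ethyl 3-hydroxy-3-[5-[(Z)-oct-2-enyl]furan-2-yl]propanoate (racemic), via lithium enolate of ethyl acetate 8 (not isolated)
Conditions: LiN(i-Pr)2, THF, −78 °C; then 6, −78 °C
Reagents that add atoms: none
Why: Acetate aldol addition of the preformed lithium ester enolate to the non-enolisable furaldehyde; the new carbinol centre is left racemic on purpose because it is ionised in step 10.

**Step 5**
Reactants: 9 ethyl 3-hydroxy-3-[5-[(Z)-oct-2-enyl]furan-2-yl]propanoate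
Product: 10 ethyl 3-[tert-butyl(dimethyl)silyl]oxy-3-[5-[(Z)-oct-2-enyl]furan-2-yl]propanoate (racemic)
Conditions: TBSCl, imidazole, DMF, rt
Reagents that add atoms: tert-butyldimethylsilyl chloride, CC(C)(C)[Si](C)(C)Cl
Why: Imidazole-promoted silylation of a secondary alcohol, which also blocks retro-aldol cleavage and dehydration of the β-hydroxy ester in the following steps.

**Step 6**
Reactants: 10 ethyl 3-[tert-butyl(dimethyl)silyl]oxy-3-[5-[(Z)-oct-2-enyl]furan-2-yl]propanoate
Product: 11 3-[tert-butyl(dimethyl)silyl]oxy-3-[5-[(Z)-oct-2-enyl]furan-2-yl]propanal (racemic)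
Conditions: i-Bu2AlH, CH2Cl2, −78 °C; aqueous work-up
Reagents that add atoms: none
Why: Partial ester reduction with i-Bu2AlH stops at the aldehyde because the tetrahedral aluminium hemiacetal persists at −78 °C until aqueous work-up.

**Step 7**
Reactants: 11 3-[tert-butyl(dimethyl)silyl]oxy-3-[5-[(Z)-oct-2-enyl]furan-2-yl]propanal; 12 (4-carboxybutyl)triphenylphosphonium bromide
Product: 14 (5Z)-8-[tert-butyl(dimethyl)silyl]oxy-8-[5-[(Z)-oct-2-enyl]furan-2-yl]oct-5-enoic acid (racemic), via phosphonium ylide 13 (not isolated)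
Conditions: 12, KN(SiMe3)2 (2 equiv per 12), THF, 0 °C; then 11, −78 °C to rt; aq. KH2PO4
Reagents that add atoms: none
Why: Wittig olefination with a non-stabilised ylide under lithium-free conditions goes through the kinetically favoured cis-oxaphosphetane and so sets the 5Z alkene, the second equivalent of base holding the carboxylate as a spectator and addition at −78 °C outrunning β-elimination of the silyloxy group.

**Step 8**
Reactants: 14 (5Z)-8-[tert-butyl(dimethyl)silyl]oxy-8-[5-[(Z)-oct-2-enyl]furan-2-yl]oct-5-enoic acid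
Product: 15 methyl (5Z)-8-[tert-butyl(dimethyl)silyl]oxy-8-[5-[(Z)-oct-2-enyl]furan-2-yl]oct-5-enoate (racemic)
Conditions: MeI, K2CO3, DMF, rt
Reagents that add atoms: iodomethane, CI
Why: SN2 O-alkylation of the potassium carboxylate, neutral toward the furan, the silyl ether and both Z alkenes.

**Step 9**
Reactants: 15 methyl (5Z)-8-[tert-butyl(dimethyl)silyl]oxy-8-[5-[(Z)-oct-2-enyl]furan-2-yl]oct-5-enoate
Product: 16 methyl (5Z)-8-hydroxy-8-[5-[(Z)-oct-2-enyl]furan-2-yl]oct-5-enoate (racemic)
Conditions: Bu4NF, AcOH, THF, 0 °C to rt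
Reagents that add atoms: none
Why: Fluoride-driven cleavage of the Si–O bond, with acetic acid buffering the alkoxide so that the methyl ester and the furylcarbinol do not meet strong base.

**Step 10**
Reactants: 16 methyl (5Z)-8-hydroxy-8-[5-[(Z)-oct-2-enyl]furan-2-yl]oct-5-enoate
Product: 18 methyl (5Z)-7-[(1S,2R)-2-hydroxy-2-[(Z)-oct-2-enyl]-5-oxocyclopent-3-en-1-yl]hept-5-enoate, via hydroxypentadienyl cation 17 (not isolated)
Conditions: (R)-3,3'-bis(2,4,6-triisopropylphenyl)-1,1'-binaphthyl-2,2'-diyl hydrogen phosphate (10 mol %), H2O (5 equiv), toluene, 40 °C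
Reagents that add atoms: water, O
Why: Proposed new method: the acid ionises either enantiomer of 16 to the same furfuryl cation, water adds at the octenyl-bearing furan carbon (C12), the hemiketal opens to the 1,4-dihydroxypentadienyl cation 17 over C8–C12 paired with the chiral phosphate, and this cation closes to the C8–C12 bond, after which the oxyallyl cation loses a proton to give the enone. The closest known reactions are the racemic oxa-Piancatelli rearrangement of 5-alkyl-2-furylcarbinols to 4-alkyl-4-hydroxycyclopentenones and the chiral-phosphoric-acid-catalysed aza-Piancatelli rearrangement with anilines; what is new is enantiocontrol by the phosphate when water is the nucleophile. The cyclopentenone ring is closed by thermal conrotatory 4π electrocyclisation of the pentadienyl cation. C12 is set by the phosphate, which is hydrogen-bonded to both hydroxyl groups of 17 and so favours one sense of conrotation, and C8 follows from C12 because conrotation of the cation with the C7 chain and the C12 hydroxyl both outward places them trans. The step needs closure to be faster than proton loss from C7 or C13 and needs both Z alkenes to stay out of the cationic array: the 5-alkyl group stabilises positive charge at C12 so that a weak acid at 40 °C should suffice, each alkene is separated from the cation by one methylene, and the quaternary C12 blocks the usual acid-promoted isomerisation of the product.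

**Step 11**
Reactants: 18 methyl (5Z)-7-[(1S,2R)-2-hydroxy-2-[(Z)-oct-2-enyl]-5-oxocyclopent-3-en-1-yl]hept-5-enoate
Product: 19 methyl (5Z)-7-[(1S,2R)-2-[tert-butyl(dimethyl)silyl]oxy-2-[(Z)-oct-2-enyl]-5-oxocyclopent-3-en-1-yl]hept-5-enoate
Conditions: TBSOTf, 2,6-lutidine, CH2Cl2, −78 to 0 °C
Reagents that add atoms: tert-butyldimethylsilyl triflate, CC(C)(C)[Si](C)(C)OS(=O)(=O)C(F)(F)F
Why: Silylation of the tertiary alcohol with a silyl triflate and a hindered pyridine base, which does not enolise the ketone and which blocks retro-aldol opening of the β-hydroxy ketone (a path that would racemise C12) in the basic steps that follow.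

**Step 12**
Reactants: 19 methyl (5Z)-7-[(1S,2R)-2-[tert-butyl(dimethyl)silyl]oxy-2-[(Z)-oct-2-enyl]-5-oxocyclopent-3-en-1-yl]hept-5-enoate
Product: 20 10,11-epoxide of 19 (methyl (5Z)-7-[2-[tert-butyl(dimethyl)silyl]oxy-3,4-epoxy-2-[(Z)-oct-2-enyl]-5-oxocyclopentyl]hept-5-enoate; C8 and C12 as in 19; mixture of epoxide diastereomers)
Conditions: 30% H2O2, NaOH (cat.), MeOH, −20 to 0 °C
Reagents that add atoms: hydrogen peroxide, OO
Why: Weitz–Scheffer nucleophilic epoxidation, in which hydroperoxide adds to C11 of the only enone and the enolate closes on the O–O bond while the isolated Z alkenes are inert and excess H2O2 keeps the medium too weakly basic for fast enolisation at C8; the two epoxide centres are not controlled and are erased in step 13.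

**Step 13**
Reactants: 20 10,11-epoxide of 19
Product: 22 methyl (5Z)-7-[(1S,2S)-2-[tert-butyl(dimethyl)silyl]oxy-4-chloro-2-[(Z)-oct-2-enyl]-5-oxocyclopent-3-en-1-yl]hept-5-enoate, via chlorohydrin 21 (not isolated)
Conditions: HCl (4 M in dioxane), CH2Cl2, 0 °C to rt
Reagents that add atoms: hydrogen chloride, Cl
Why: Acid-promoted opening of the α,β-epoxy ketone by chloride at C10 (SN2 at the carbon α to the carbonyl, C11 being shielded by the quaternary C12) and dehydration of the resulting β-hydroxy ketone, the known conversion of 2,3-epoxycycloalkanones into 2-chlorocycloalkenones, under anhydrous conditions that a tertiary silyl ether should tolerate.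

**Step 14**
Reactants: 22 methyl (5Z)-7-[(1S,2S)-2-[tert-butyl(dimethyl)silyl]oxy-4-chloro-2-[(Z)-oct-2-enyl]-5-oxocyclopent-3-en-1-yl]hept-5-enoate
Product: 23 methyl (5Z)-7-[(2R)-2-[tert-butyl(dimethyl)silyl]oxy-4-chloro-2-[(Z)-oct-2-enyl]-5-oxo-1-(phenylselanyl)cyclopent-3-en-1-yl]hept-5-enoate (C8 epimers)
Conditions: LiN(SiMe3)2, THF, −78 °C; then PhSeBr, −78 °C
Reagents that add atoms: phenylselenenyl bromide, Br[Se]c1ccccc1
Why: α-Selenenylation of a ketone enolate: C8 is the only enolisable position of the ketone (C12 is quaternary and the ester is far less acidic toward this base), the lithium dienolate is attacked at carbon by PhSeBr, and the new C8 centre need not be controlled because it becomes trigonal in step 15.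

**Step 15**
Reactants: 23 C8 selenide
Product: 25 methyl (5Z,7E)-7-[(2R)-2-[tert-butyl(dimethyl)silyl]oxy-4-chloro-2-[(Z)-oct-2-enyl]-5-oxocyclopent-3-en-1-ylidene]hept-5-enoate, via selenoxide 24 (not isolated)
Conditions: 30% H2O2, pyridine, CH2Cl2, 0 °C to rt
Reagents that add atoms: none
Why: Selenoxide syn-elimination: oxidation at selenium is much faster than at the alkenes, C12 carries no hydrogen so only the allylic C7–H can be removed, and the exocyclic C7=C8 alkene should form mainly as the E isomer with C6 anti to the C9 carbonyl, any 7Z isomer being separable by chromatography.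

**Step 16**
Reactants: 25 O12-silyl chlorovulone I
Product: 26 chlorovulone I, methyl (5Z,7E)-7-[(2R)-4-chloro-2-hydroxy-2-[(Z)-oct-2-enyl]-5-oxocyclopent-3-en-1-ylidene]hept-5-enoate
Conditions: 48% aq. HF, MeCN, 0 °C to rt
Reagents that add atoms: none
Why: Acidic fluoride desilylation of the hindered tertiary silyl ether without basic intermediates, so that the cross-conjugated chlorodienone, the ester and the C12 configuration are preserved (the tertiary C–O bond should not ionise because the cation would sit between two electron-poor enone units).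

**Compound list**
1 | (Z)-oct-2-en-1-ol | CCCCC/C=C\CO | starting material
2 | (Z)-1-bromooct-2-ene | CCCCC/C=C\CBr | intermediate
3 | furan | c1ccoc1 | starting material
4 | 2-furyllithium | [Li]c1ccco1 | intermediate (not isolated)
5 | 2-[(Z)-oct-2-enyl]furan | CCCCC/C=C\Cc1ccco1 | intermediate
6 | 5-[(Z)-oct-2-enyl]furan-2-carbaldehyde | CCCCC/C=C\Cc1ccc(C=O)o1 | intermediate
7 | ethyl acetate | CCOC(C)=O | starting material
8 | lithium enolate of ethyl acetate | [Li]OC(=C)OCC | intermediate (not isolated)
9 | ethyl 3-hydroxy-3-[5-[(Z)-oct-2-enyl]furan-2-yl]propanoate (racemic) | CCCCC/C=C\Cc1ccc(o1)C(O)CC(=O)OCC | intermediate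
10 | ethyl 3-[tert-butyl(dimethyl)silyl]oxy-3-[5-[(Z)-oct-2-enyl]furan-2-yl]propanoate (racemic) | CCCCC/C=C\Cc1ccc(o1)C(O[Si](C)(C)C(C)(C)C)CC(=O)OCC | intermediate
11 | 3-[tert-butyl(dimethyl)silyl]oxy-3-[5-[(Z)-oct-2-enyl]furan-2-yl]propanal (racemic) | CCCCC/C=C\Cc1ccc(o1)C(O[Si](C)(C)C(C)(C)C)CC=O | intermediate
12 | (4-carboxybutyl)triphenylphosphonium bromide | OC(=O)CCCC[P+](c1ccccc1)(c1ccccc1)c1ccccc1.[Br-] | starting material
13 | phosphonium ylide, potassium 5-(triphenylphosphoranylidene)pentanoate | [K+].[O-]C(=O)CCCC=P(c1ccccc1)(c1ccccc1)c1ccccc1 | intermediate (not isolated)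
14 | (5Z)-8-[tert-butyl(dimethyl)silyl]oxy-8-[5-[(Z)-oct-2-enyl]furan-2-yl]oct-5-enoic acid (racemic) | CCCCC/C=C\Cc1ccc(o1)C(O[Si](C)(C)C(C)(C)C)C/C=C\CCCC(=O)O | intermediate
15 | methyl (5Z)-8-[tert-butyl(dimethyl)silyl]oxy-8-[5-[(Z)-oct-2-enyl]furan-2-yl]oct-5-enoate (racemic) | CCCCC/C=C\Cc1ccc(o1)C(O[Si](C)(C)C(C)(C)C)C/C=C\CCCC(=O)OC | intermediate
16 | methyl (5Z)-8-hydroxy-8-[5-[(Z)-oct-2-enyl]furan-2-yl]oct-5-enoate (racemic) | CCCCC/C=C\Cc1ccc(o1)C(O)C/C=C\CCCC(=O)OC | intermediate (key-step precursor)
17 | 1,4-dihydroxypentadienyl cation over C8–C12 (C10=C11 cis, C7 chain outward), paired with the chiral phosphate | CCCCC/C=C\CC(=[OH+])/C=C\C(O)=C\C/C=C\CCCC(=O)OC | intermediate (not isolated)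
18 | methyl (5Z)-7-[(1S,2R)-2-hydroxy-2-[(Z)-oct-2-enyl]-5-oxocyclopent-3-en-1-yl]hept-5-enoate (8S,12R; C7 chain trans to OH) | CCCCC/C=C\C[C@@]1(O)C=CC(=O)[C@H]1C/C=C\CCCC(=O)OC | intermediate (key-step product)
19 | methyl (5Z)-7-[(1S,2R)-2-[tert-butyl(dimethyl)silyl]oxy-2-[(Z)-oct-2-enyl]-5-oxocyclopent-3-en-1-yl]hept-5-enoate | CCCCC/C=C\C[C@@]1(O[Si](C)(C)C(C)(C)C)C=CC(=O)[C@H]1C/C=C\CCCC(=O)OC | intermediate
20 | 10,11-epoxide of 19 (C8 and C12 as in 19; epoxide diastereomers) | CCCCC/C=C\C[C@@]1(O[Si](C)(C)C(C)(C)C)C2OC2C(=O)[C@H]1C/C=C\CCCC(=O)OC | intermediate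
21 | chlorohydrin, trans-10-chloro-11-hydroxy ketone from 20 | CCCCC/C=C\C[C@@]1(O[Si](C)(C)C(C)(C)C)C(O)C(Cl)C(=O)[C@H]1C/C=C\CCCC(=O)OC | intermediate (not isolated)
22 | methyl (5Z)-7-[(1S,2S)-2-[tert-butyl(dimethyl)silyl]oxy-4-chloro-2-[(Z)-oct-2-enyl]-5-oxocyclopent-3-en-1-yl]hept-5-enoate (same spatial arrangement as 19; the C12 descriptor changes only because chlorine raises the rank of C11) | CCCCC/C=C\C[C@@]1(O[Si](C)(C)C(C)(C)C)C=C(Cl)C(=O)[C@H]1C/C=C\CCCC(=O)OC | intermediate
23 | methyl (5Z)-7-[(2R)-2-[tert-butyl(dimethyl)silyl]oxy-4-chloro-2-[(Z)-oct-2-enyl]-5-oxo-1-(phenylselanyl)cyclopent-3-en-1-yl]hept-5-enoate (C8 epimers) | CCCCC/C=C\C[C@@]1(O[Si](C)(C)C(C)(C)C)C=C(Cl)C(=O)C1([Se]c2ccccc2)C/C=C\CCCC(=O)OC | intermediate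
24 | selenoxide of 23 | CCCCC/C=C\C[C@@]1(O[Si](C)(C)C(C)(C)C)C=C(Cl)C(=O)C1([Se](=O)c2ccccc2)C/C=C\CCCC(=O)OC | intermediate (not isolated)
25 | methyl (5Z,7E)-7-[(2R)-2-[tert-butyl(dimethyl)silyl]oxy-4-chloro-2-[(Z)-oct-2-enyl]-5-oxocyclopent-3-en-1-ylidene]hept-5-enoate | CCCCC/C=C\C[C@@]1(O[Si](C)(C)C(C)(C)C)C=C(Cl)C(=O)/C1=C/C=C\CCCC(=O)OC | intermediate
26 | chlorovulone I, methyl (5Z,7E)-7-[(2R)-4-chloro-2-hydroxy-2-[(Z)-oct-2-enyl]-5-oxocyclopent-3-en-1-ylidene]hept-5-enoate | CCCCC/C=C\C[C@@]1(O)C=C(Cl)C(=O)/C1=C/C=C\CCCC(=O)OC | target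

**Count**
Total step count: 16. Longest linear sequence: 16 steps (from (Z)-oct-2-en-1-ol 1; 15 from furan 3).

**Steps most likely to fail**

Step 10 (new method). Water competes with the phosphate for hydrogen bonding to the cation, so the two senses of conrotation may be poorly discriminated and the enantiomeric excess low. Proton loss from C7 of the furfuryl cation toward a conjugated furyl diene may also compete with closure. The fallback sets out from 16 and uses the known racemic oxa-Piancatelli rearrangement (ZnCl2, dioxane–water, 60 °C). This should give 18 together with its enantiomer, methyl (5Z)-7-[(1R,2S)-2-hydroxy-2-[(Z)-oct-2-enyl]-5-oxocyclopent-3-en-1-yl]hept-5-enoate F1. The racemate is resolved by preparative HPLC on a cellulose tris(3,5-dimethylphenylcarbamate) stationary phase, F1 is discarded, and the route is rejoined at 18.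

Step 14. Carbon–selenium bond formation at C8, next to the quaternary C12, may be slow, which would give the lithium dienolate time to expel the C12 silyloxy group. The fallback sets out from 22. The enolate is trapped on oxygen as it forms (LiN(SiMe3)2 in the presence of Me3SiCl, THF, −78 °C) to give the silyl dienol ether methyl (5Z)-7-[(3R)-3-[tert-butyl(dimethyl)silyl]oxy-5-chloro-3-[(Z)-oct-2-enyl]-1-(trimethylsilyloxy)cyclopenta-1,4-dien-2-yl]hept-5-enoate F2. Saegusa–Ito oxidation of F2 with stoichiometric Pd(OAc)2 in MeCN then removes a C7 hydrogen by β-hydride elimination (no other β-hydrogen is available) and delivers 25 directly, where the route is rejoined.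

Step 12. Base-induced enolisation at C8 and β-elimination of the C12 silyloxy group may be faster than hydroperoxide addition at the hindered C11. The fallback sets out from 18 and postpones silylation, so that the C12 oxygen is a poor leaving group during the basic step. 18 is epoxidised as the free alcohol (30% H2O2, cat. NaOH, MeOH, −20 °C) to the epoxy alcohol methyl (5Z)-7-[2-hydroxy-3,4-epoxy-2-[(Z)-oct-2-enyl]-5-oxocyclopentyl]hept-5-enoate F3. HCl in dioxane converts F3 through the transient chlorohydrin, the 10-chloro-11,12-dihydroxy ketone F4, into the chloro hydroxy enone methyl (5Z)-7-[(1S,2S)-4-chloro-2-hydroxy-2-[(Z)-oct-2-enyl]-5-oxocyclopent-3-en-1-yl]hept-5-enoate F5. Silylation of F5 (TBSOTf, 2,6-lutidine, CH2Cl2, −78 °C) rejoins the route at 22.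

**Further compounds**
F1 | step 10 | methyl (5Z)-7-[(1R,2S)-2-hydroxy-2-[(Z)-oct-2-enyl]-5-oxocyclopent-3-en-1-yl]hept-5-enoate (enantiomer of 18) | CCCCC/C=C\C[C@]1(O)C=CC(=O)[C@@H]1C/C=C\CCCC(=O)OC
F2 | step 14 | methyl (5Z)-7-[(3R)-3-[tert-butyl(dimethyl)silyl]oxy-5-chloro-3-[(Z)-oct-2-enyl]-1-(trimethylsilyloxy)cyclopenta-1,4-dien-2-yl]hept-5-enoate (silyl dienol ether of 22) | CCCCC/C=C\C[C@@]1(O[Si](C)(C)C(C)(C)C)C=C(Cl)C(O[Si](C)(C)C)=C1C/C=C\CCCC(=O)OC
F3 | step 12 | methyl (5Z)-7-[2-hydroxy-3,4-epoxy-2-[(Z)-oct-2-enyl]-5-oxocyclopentyl]hept-5-enoate (C8 and C12 as in 18; epoxide diastereomers) | CCCCC/C=C\C[C@@]1(O)C2OC2C(=O)[C@H]1C/C=C\CCCC(=O)OC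
F4 | step 12 | 10-chloro-11,12-dihydroxy ketone from F3 (transient chlorohydrin) | CCCCC/C=C\C[C@@]1(O)C(O)C(Cl)C(=O)[C@H]1C/C=C\CCCC(=O)OC
F5 | step 12 | methyl (5Z)-7-[(1S,2S)-4-chloro-2-hydroxy-2-[(Z)-oct-2-enyl]-5-oxocyclopent-3-en-1-yl]hept-5-enoate | CCCCC/C=C\C[C@@]1(O)C=C(Cl)C(=O)[C@H]1C/C=C\CCCC(=O)OC
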